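**Retrosynthetic overview**
1. Target 10 ⇒ its tri-O-benzyl ether 9 (neutral hydrogenolysis last).
2. 9 ⇒ both aryl–CH2 bonds cut at once: aryl dibromide 8 as electrophile plus two boron homoenolates 6 (CH2–B on the carbon β to the ring carbonyl), joined by a twofold Csp3–Csp2 Suzuki coupling.
3. 6 ⇒ butyrylfilicinic acid 4 + ICH2Bpin 5 (C-alkylation); 4 ⇒ dearomatising gem-dimethylation of phlorbutyrophenone 3.
4. 8 ⇒ 3 by ring dibromination and O-benzylation; 3 ⇒ phloroglucinol 1 + butanoyl chloride 2.
5. Ring order: the benzene ring is bought, the two dimethyl-dienone rings are made from it by dearomatisation (step 2), and the three rings are joined last.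

Assumption: the target has no stereocentre (achiral, freely tautomerising enols), so there is no enantiomer to select; the tautomer of the given SMILES is drawn throughout.

**Step 1**
Reactants: 1 phloroglucinol; 2 butanoyl chloride
Product: 3 1-(2,4,6-trihydroxyphenyl)butan-1-one (phlorbutyrophenone)
Conditions: AlCl3 (3.5 equiv), PhNO2, 60 °C; ice/aq. HCl
Reagents that add atoms: none
Why: Friedel–Crafts C-acylation of the very electron-rich triol stops at the mono-ketone because the chelated acyl group deactivates the ring, and no stereocentre is formed.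

**Step 2**
Reactants: 3 phlorbutyrophenone
Product: 4 butyrylfilicinic acid (2-butanoyl-3,5-dihydroxy-6,6-dimethylcyclohexa-2,4-dien-1-one)
Conditions: NaOMe (3.0 equiv), MeI (2.4 equiv), MeOH, 0 °C → rt; aq. HCl; crystallisation/chromatography
Reagents that add atoms: iodomethane, CI
Why: Twofold C-methylation of the phloroglucinol anion at one ring carbon (dearomatising enolate alkylation) gives the gem-dimethyl dienone as the main product at this stoichiometry, with over-methylated by-products separated, and the new quaternary carbon carries two identical methyl groups so it is not a stereocentre.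

**Step 3**
Reactants: 4 butyrylfilicinic acid; 5 2-(iodomethyl)-4,4,5,5-tetramethyl-1,3,2-dioxaborolane (ICH2Bpin)
Product: 6 2-butanoyl-3,5-dihydroxy-6,6-dimethyl-4-[(4,4,5,5-tetramethyl-1,3,2-dioxaborolan-2-yl)methyl]cyclohexa-2,4-dien-1-one
Conditions: LiOtBu (1.0 equiv), THF, 0 °C; then 5 (1.1 equiv), 0 → 40 °C; pH 5 buffer work-up
Reagents that add atoms: none
Why: Enolate alkylation of the chelated lithium salt at its only free ring carbon with the SN2-activated α-boryl iodide puts boron on the carbon β to the ring carbonyl (a boron homoenolate), the aprotic lithium-chelated conditions favouring C- over O-alkylation, and no stereocentre is formed.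

**Step 4**
Reactants: 3 phlorbutyrophenone
Product: 8 1-[2,4,6-tris(benzyloxy)-3,5-dibromophenyl]butan-1-one, via 3,5-dibromophlorbutyrophenone 7 (not isolated)
Conditions: Br2 (2.0 equiv), DMF, 0 °C; then K2CO3 (7 equiv), BnBr (3.6 equiv), Bu4NI (cat.), 70 °C
Reagents that add atoms: bromine, BrBr; benzyl bromide, BrCc1ccccc1
Why: Electrophilic aromatic bromination fills the two free ring positions and Williamson etherification in the same pot caps the three phenols, which turns the ring carbons into electrophilic C–Br sites and removes the phenoxides that would make the later diarylmethane-type bonds base-labile, with no stereocentre involved.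

**Step 5**
Reactants: 8 tribenzyl dibromide (1 equiv); 6 boron homoenolate (2.6 equiv)
Product: 9 1-[2,4,6-tris(benzyloxy)-3,5-bis[(5-butanoyl-2,6-dihydroxy-3,3-dimethyl-4-oxocyclohexa-1,5-dien-1-yl)methyl]phenyl]butan-1-one
Conditions: Pd(OAc)2 (10 mol %), SPhos (20 mol %), K3PO4 (8 equiv), degassed 1,4-dioxane/H2O 5:1, 80 °C; aq. citric acid to pH 3
Reagents that add atoms: none
Why: In this twofold Suzuki–Miyaura Csp3–Csp2 coupling the CH2–B carbon of 6 acts as a homoenolate nucleophile and the aryl C–Br carbon, normally the nucleophilic site of a phloroglucinol, is the electrophile, which should work because the allyl/benzyl-like boronate transmetalates readily, the Pd–CH2 intermediate has no β-hydrogen and the benzyl ethers block base-induced retro-Michael scrambling, and no stereocentre is formed.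

**Step 6**
Reactants: 9 tri-O-benzyl ether of the target
Product: 10 1-[3,5-bis[(5-butanoyl-2,6-dihydroxy-3,3-dimethyl-4-oxocyclohexa-1,5-dien-1-yl)methyl]-2,4,6-trihydroxyphenyl]butan-1-one (target)
Conditions: H2 (1 atm), 10% Pd/C, EtOAc/MeOH 1:1, rt
Reagents that add atoms: none
Why: Catalytic hydrogenolysis of the three aryl benzyl ethers under neutral conditions frees the phenols without touching the enolised β-triketones, the hindered aryl ketone or the base-sensitive methylene bridges, and the product is achiral.

**Compound list**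
1 | phloroglucinol (benzene-1,3,5-triol) | Oc1cc(O)cc(O)c1 | starting material
2 | butanoyl chloride | CCCC(Cl)=O | starting material
3 | 1-(2,4,6-trihydroxyphenyl)butan-1-one (phlorbutyrophenone) | CCCC(=O)c1c(O)cc(O)cc1O | intermediate
4 | butyrylfilicinic acid (2-butanoyl-3,5-dihydroxy-6,6-dimethylcyclohexa-2,4-dien-1-one) | CCCC(=O)C1=C(O)C=C(O)C(C)(C)C1=O | intermediate
5 | 2-(iodomethyl)-4,4,5,5-tetramethyl-1,3,2-dioxaborolane (ICH2Bpin) | CC1(C)OB(CI)OC1(C)C | starting material
6 | 2-butanoyl-3,5-dihydroxy-6,6-dimethyl-4-[(4,4,5,5-tetramethyl-1,3,2-dioxaborolan-2-yl)methyl]cyclohexa-2,4-dien-1-one | CCCC(=O)C1=C(O)C(CB2OC(C)(C)C(C)(C)O2)=C(O)C(C)(C)C1=O | intermediate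
7 | 1-(3,5-dibromo-2,4,6-trihydroxyphenyl)butan-1-one | CCCC(=O)c1c(O)c(Br)c(O)c(Br)c1O | intermediate
8 | 1-[2,4,6-tris(benzyloxy)-3,5-dibromophenyl]butan-1-one | CCCC(=O)c1c(OCc2ccccc2)c(Br)c(OCc3ccccc3)c(Br)c1OCc4ccccc4 | intermediate
9 | 1-[2,4,6-tris(benzyloxy)-3,5-bis[(5-butanoyl-2,6-dihydroxy-3,3-dimethyl-4-oxocyclohexa-1,5-dien-1-yl)methyl]phenyl]butan-1-one | CCCC(=O)C1=C(O)C(Cc2c(OCc4ccccc4)c(CC3=C(O)C(C)(C)C(=O)C(C(=O)CCC)=C3O)c(OCc5ccccc5)c(C(=O)CCC)c2OCc6ccccc6)=C(O)C(C)(C)C1=O | intermediate
10 | 1-[3,5-bis[(5-butanoyl-2,6-dihydroxy-3,3-dimethyl-4-oxocyclohexa-1,5-dien-1-yl)methyl]-2,4,6-trihydroxyphenyl]butan-1-one | CCCC(=O)C1=C(O)C(Cc2c(O)c(CC3=C(O)C(C)(C)C(=O)C(C(=O)CCC)=C3O)c(O)c(C(=O)CCC)c2O)=C(O)C(C)(C)C1=O | target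

**Step count and risks**
Total steps: 6. Longest linear sequence: 5 (steps 1, 2, 3, 5, 6); step 4 is the short second branch from 3.

Steps most likely to fail:

Step 5, the twofold coupling. The likeliest failure is protodeboronation of 6 in hot aqueous base before it transmetalates to the hindered aryl bromide. The fallback changes the homoenolate metal so that no base is needed. It sets out from 4, whose lithium enolate (LiOtBu, THF) is alkylated with tributyl(iodomethyl)stannane to give 2-butanoyl-3,5-dihydroxy-6,6-dimethyl-4-[(tributylstannyl)methyl]cyclohexa-2,4-dien-1-one F1. Two equivalents of F1 are then joined to 8 by a base-free Stille coupling (Pd2(dba)3/XPhos, CuI, dioxane, 90 °C), which comes back to the route at 9.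

Step 3, the C-alkylation with ICH2Bpin. The risk is O-alkylation through a boron-ate 1,2-shift, or double alkylation. The fallback makes the C–CH2 bond first and brings in boron afterwards. It sets out from 4, which with Eschenmoser's salt (CH2Cl2, rt) gives the Mannich base 2-butanoyl-4-[(dimethylamino)methyl]-3,5-dihydroxy-6,6-dimethylcyclohexa-2,4-dien-1-one F2. Warming F2 with B2pin2 and a CuCl/phosphine catalyst expels dimethylamine to the transient methylene-trione, and conjugate addition of Cu–Bpin to its exocyclic carbon comes back to the route at 6.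

Step 6, the hydrogenolysis. The three benzyl ethers are hindered and sit next to an aryl ketone that may be over-reduced. The fallback uses acid-labile acetal protection instead. It sets out from 7, isolated this time after the bromination half of step 4, and MOMCl/i-Pr2NEt in CH2Cl2 gives 1-[3,5-dibromo-2,4,6-tris(methoxymethoxy)phenyl]butan-1-one F3. Coupling of F3 with 6 under the conditions of step 5 gives 1-[3,5-bis[(5-butanoyl-2,6-dihydroxy-3,3-dimethyl-4-oxocyclohexa-1,5-dien-1-yl)methyl]-2,4,6-tris(methoxymethoxy)phenyl]butan-1-one F4. Treatment of F4 with 1 M HCl in MeOH at 40 °C removes the acetals and comes back to the route at 10.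

**Further compounds**
F1 | step 5 | 2-butanoyl-3,5-dihydroxy-6,6-dimethyl-4-[(tributylstannyl)methyl]cyclohexa-2,4-dien-1-one | CCCC(=O)C1=C(O)C(C[Sn](CCCC)(CCCC)CCCC)=C(O)C(C)(C)C1=O
F2 | step 3 | 2-butanoyl-4-[(dimethylamino)methyl]-3,5-dihydroxy-6,6-dimethylcyclohexa-2,4-dien-1-one | CCCC(=O)C1=C(O)C(CN(C)C)=C(O)C(C)(C)C1=O
F3 | step 6 | 1-[3,5-dibromo-2,4,6-tris(methoxymethoxy)phenyl]butan-1-one | CCCC(=O)c1c(OCOC)c(Br)c(OCOC)c(Br)c1OCOC
F4 | step 6 | 1-[3,5-bis[(5-butanoyl-2,6-dihydroxy-3,3-dimethyl-4-oxocyclohexa-1,5-dien-1-yl)methyl]-2,4,6-tris(methoxymethoxy)phenyl]butan-1-one | CCCC(=O)C1=C(O)C(Cc2c(OCOC)c(CC3=C(O)C(C)(C)C(=O)C(C(=O)CCC)=C3O)c(OCOC)c(C(=O)CCC)c2OCOC)=C(O)C(C)(C)C1=O
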